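The constants used here stand for no real mixture; what happens was integrated by code.

At early times the flask is a matter of E meeting Z, and I start there to see how soon that is over.

    E + Z → D + Q (k1 = 1.1 L mol⁻¹ s⁻¹)
    D → L (k2 = 0.060 s⁻¹)
    E + Q → E.Q (k3 = 0.082 L mol⁻¹ s⁻¹)
    L → J (k4 = 0.024 s⁻¹)

all flasks: E 0.40 M; Z 1.20 M

|  | time |
|---|---|
| maple | 25 s |
| elm | 50 s |

- which of these there is most of at the end, counted by the E in it, maple (E.Q / L / D / J)
- which of these there is most of at the end, counted by the E in it, elm (E.Q / L / D / J)
- how much there is at the end of the one of these that leads, in percent of the E charged: maple
- how much there is at the end of the one of these that leads, in percent of the E charged: elm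

In maple, with Z in excess, E falls roughly in a pseudo-first-order way, with a half-life of 0.53 s by step 1 alone at Z as charged, and elm carries the same charge. At Z as charged, the first-order constant of E's loss is 22.0 times that of D going on, and the constant of the step that makes E.Q is 0.0745 of the one that makes D. So I count the E charged as D at time zero and reckon in fractions of that charge along the chain D → L → J.

My bench rule takes the symmetric case as the zero of the scale. With two equal constants, the middle species peaks at the inverse of that constant and holds 36.8% of the charge. Putting in the geometric mean of the two constants gives 26.4 s.

But here the ratio of the constants is 2.50, not one, so I solve the chain. The peak time of L in that chain is the logarithm of the ratio of the two constants divided by their difference, 25.5 s. The rule's time survives, but its height stops working: the chain's peak holds 54.3%, more than the symmetric share.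

Maple is read at 25 s, almost on that peak. I get L at 54.3%, D at 22.3% and J at 23.4%, so L leads. Elm is read at 50 s, where I get L at 41.9% and J at 53.1%, so J leads.

The forecast names L at 53.5% for maple, with L “near its maximum”, and J at 51.5% for elm, each lower than my figure.

The simulation gives L at 53.3% in maple and J at 51.4% in elm, each lower than my figure. At the end of elm, twice my peak time, L is made more slowly than it is used up, at 0.310 of that rate, each step taken net. The peak time serves again on elm's charge read at 20 s, which is 0.784 of it, still on the rising side: that neighbour holds L in the lead at 51.5%, with J at 15.6%.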